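A surplus of 0.0100 M of G over Q is what ash has to finish on, against 0.160 M in elm.

all flasks: temperature 70 °C

| flask | Q | G | Z | remark | time |
|---|---|---|---|---|---|
| north-west | 0.20 M | 0.32 M | 14 mM | run made earlier |  |
| east | 0.20 M | 0.21 M | 7 mM | run made earlier |  |
| elm | 0.050 M | 0.210 M | 14 mM |  | 6.0 min |
| ash | 0.20 M | 0.210 M | 14 mM |  | 25 min |

| run | time / min | E / % | Q / % |
|---|---|---|---|
| north-west | 1.33 | 82 | 14 |
| north-west | 2.50 | 94 | 7 |
| north-west | 4.00 | 97 | 2 |
| north-west | 5.00 | 99 | 3 |
| east | 1.33 | 50 | 48 |
| east | 2.50 | 65 | 38 |
| east | 4.00 | 71 | 33 |
| east | 5.00 | 72 | 27 |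

(readings scatter by 1.5 percentage points)

- for E the J are counted in
- the numbers in the tables scatter with a standard deviation of 1.5 percentage points
- candidate steps: G <-> D; Q + G + Z -> Z + E; G + E <-> J

- the flask that ends with the higher amount of E, in percent of the Q charged, or "neither" when 2 percentage points or less lies between them (elm / ash / neither)
- final E, as a percentage of the Q charged, in elm
- final E, as a percentage of the Q charged, in ash

I turn the catalyst first. By hand, Z should scale the pace. With the rate written as a constant times Q times G, the first readings give 7.49 /M/min in the north-west run and 3.78 /M/min in the east run. That is half the constant, with 7 mM of Z against 14 mM.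

Next comes G. By hand, one G per Q leaves the east run with 0.0750 M of G midway between 2.50 min and 5.00 min. The pace of Q over that stretch, divided by that constant and by Q, reads 0.0358 M, which is less. The difference, 0.0392 M, is the held-away G: a small correction to the charge, standing in J or D, with the scatter of the readings on it.

Then Q. I subtract Q and the held-away G from the G charged. Elm keeps 0.121 M, and on that amount alone, as a pseudo-first-order decay, Q has a half-life of 0.766 min, far shorter than the 6.0 min allowed. Ash comes out at −0.0292 M, so G is its limiting reagent, and by my reckoning E reaches 85.4% and then waits for held G to come back. That is my low mark for 25 min, since the readings give no pace of return.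

The forecast says elm, with 99% (95% to 100%) for elm and 91% (80% to 97%) for ash: “Ash is near-stoichiometric, so it crawls at the end as G is withheld.” Its ash figure stands above my mark.

The flasks give 99.5% in elm and 91.3% in ash, so elm ends higher.

    G ⇌ D (K = 5.00, k = 0.152 /min, Ea = 102 kJ/mol, ΔH = −19.0 kJ/mol)
    Q + G + Z → Z + E (k = 593 /M²/min, Ea = 42.0 kJ/mol)
    G + E ⇌ J, settled at all times (K = 1.34 /M, ΔH = −6.00 kJ/mol)
    (constants at 70 °C)

In ash, the step Q + G + Z had 91% of its turnover behind it at 5.00 min, and at 12.5 min G stood at 1.60% of its charge with Q at 11.6%. From then to 25.0 min, D fell from 0.0291 M to 0.0243 M while Q fell to 8.73%, which put ash 5.9 percentage points above the mark. With 0.080 M of Q in ash's place, the surplus of G over Q is 0.130 M, larger than the 0.0392 M read in the east run, and that flask ends at >99.9% of E with 0.0096% of its Q left, though the held-away G is no fixed amount: D alone stands there at 0.105 M at 25.0 min, above that reading.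

The runs come from a simulation on assumed constants; scatter was added.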